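Its constants stand for no real mixture, and the outcome is calculated.

I took up this flask as the early reading of a neighbour with the same charges read much later, so I wanted the reagent's books ready before opening either.

    substrate + target → side product (k1 = 1.28 /M/h)
    reagent in the reaction phase ⇌ reagent in the second phase, rate k2*([reagent in the reaction phase] - [reagent in the second phase]/K2) per volume of the first phase (K2 = 4.42, k2 = 1.69 /h)
    substrate + reagent in the reaction phase → target (k3 = 5.63 /M/h)
    reagent in the reaction phase + protic impurity → quenched reagent (k4 = 48.4 /M/h)

substrate 10 mM; reagent in the second phase 8.00 mM; protic impurity 0.500 mM; time 12 h; volume of the second phase over the first 1.0

- in percentages every species weighs as the substrate in it: one side product counts as two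
- in the second phase: reagent in the second phase; everything else is in the first
- charges count per volume of the first phase; a concentration in a rate is the amount of a species over the volume of its own phase; every rate counts per litre of the first phase
- run time (flask): 12 h

* target at 12 h, in percent of the substrate charged
* the change that raises the amount of target at 12 h, in percent of the substrate charged most ("none" if none brings more than 2 percentage points) (south-east / north / none)
* amount of target at 12 h, in percent of the substrate charged, after north

- south-east: doubling the transfer coefficient of step 2, all else as stated
- north: doubling the amount of reagent in the second phase, all else as stated

- I kept the ledger on the reagent in the second phase, the limiting reagent, since its charge of 8.00 mM stood below the 10 mM of substrate.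
- The phases relax within 0.483 h, far shorter than the run, and the chemical drain on the reaction phase is slower than transfer, so I froze the partition and carried the reaction-phase share, the fraction of unspent reagent standing in the reaction phase at partition, 18.5 %.
- Opening entry: the share put 1.48 mM in the reaction phase, which made the substrate's loss pseudo-first-order.
- Entry for target: that frozen level turned 0.949 mM of reagent into target, so I committed to 9.49 %.
- Entry for quenching: the protic impurity took 0.288 mM, while the side reaction spends no reagent and has no line.
- Closing the books: the share of what stayed unspent gave 1.25 mM at the end, so the level sags slowly.
- For the changes I scored the gain in points: north won, with 18.1 % of target after it.
- The forecast gave 7.6 %, north and 14.6 %, holding that “Yield therefore scales almost linearly with the reagent charge”.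
- The flask gave 7.69 % of target, and north was the better change, worth 7.2 percentage points against 0.22 points, reaching 14.9 %.
- The time allowed was the largest single effect on target in this flask, though not the main reason for the low figure: left until 120 h it gave 24.5 % rather than 7.69 %, a gain of 17 points that was 18 % of what was missing. The share, applied to the reagent unspent in this flask at 12.0 h, gave 1.28 mM against a reading of 1.24 mM. On the neighbour read at 50 h, the same share of its unspent reagent gave 0.909 mM, and that neighbour's reaction phase read 0.895 mM.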